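**Strategy.** Everything rests on taking the benzenoid ring B apart into three alkyne units. The structural feature used is that ring B consists of three two-carbon units, C8/C8a, C4a/C5 and C6/C7: the first two are bridged by C1–C4 of ring A, and C6/C7 with its two methyl groups corresponds to symmetric but-2-yne. A rhodium-catalysed [2+2+2] cycloaddition of a 1,7-diyne with but-2-yne therefore closes rings A and B in one operation and brings in the crowded C8–aryl bond ready-made from an aryl alkyne. The precursor is the linear ynone Ar–C≡C–CO–(CH2)3–C≡CH (Ar = 2,4,5-trimethoxyphenyl); oxidation of ring A to the methoxyquinone follows.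

Key step: step 4

Assumption: the target is drawn without a stereodescriptor, so the hindered C8–C1' biaryl axis is taken as undefined and is made in racemic form; the molecule has no stereocentre.

**Step 1**
Reactants: 1 2,4,5-trimethoxybenzaldehyde
Product: 2 1-ethynyl-2,4,5-trimethoxybenzene
Conditions: dimethyl (1-diazo-2-oxopropyl)phosphonate (1.3 equiv), K2CO3 (2 equiv), MeOH, 0 °C to rt
Reagents that add atoms: dimethyl (1-diazo-2-oxopropyl)phosphonate, COP(=O)(OC)C(=[N+]=[N-])C(C)=O (supplies the terminal alkyne carbon)
Why: Ohira–Bestmann (Seyferth–Gilbert) homologation, in which methanolysis of the reagent frees the diazomethylphosphonate anion that olefinates the non-enolisable aryl aldehyde, and loss of N2 with a 1,2-hydrogen shift then gives the terminal alkyne under mild base that the aryl ethers tolerate.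

**Step 2**
Reactants: 3 hex-5-ynoic acid
Product: 5 N-methoxy-N-methylhex-5-ynamide, via acyl imidazolide 4 (not isolated)
Conditions: CDI (1.1 equiv), CH2Cl2, rt, 1 h; then MeNH(OMe)·HCl (1.2 equiv), rt
Reagents that add atoms: N,O-dimethylhydroxylamine hydrochloride, CNOC.Cl; 1,1'-carbonyldiimidazole, O=C(n1ccnc1)n1ccnc1 (its imidazolyl group is held only in intermediate 4)
Why: Amide coupling through an acyl imidazolide, in which CDI activates the acid with loss of CO2 and the alkoxyamine then displaces imidazole to give the Weinreb amide, the terminal alkyne being inert.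

**Step 3**
Reactants: 2 1-ethynyl-2,4,5-trimethoxybenzene; 5 N-methoxy-N-methylhex-5-ynamide
Product: 8 1-(2,4,5-trimethoxyphenyl)octa-1,7-diyn-3-one, via lithium acetylide 6 (not isolated), via lithium hemiaminal chelate 7 (not isolated)
Conditions: 2 (1.2 equiv), n-BuLi (1.15 equiv), THF, −78 °C; then 5, −78 to −20 °C; inverse quench into cold 1 M HCl
Reagents that add atoms: n-butyllithium, [Li]CCCC (its lithium is held only in intermediates 6 and 7)
Why: Weinreb ketone synthesis, in which the aryl acetylide (a weaker base than an alkyl acetylide, so it should not deprotonate the terminal alkyne of 5) adds once to give the chelated adduct 7, which persists until the cold acidic quench releases the ynone and protonates the liberated amine before it can add to the ynone.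

**Step 4**
Reactants: 8 1-(2,4,5-trimethoxyphenyl)octa-1,7-diyn-3-one; 9 but-2-yne
Product: 10 6,7-dimethyl-8-(2,4,5-trimethoxyphenyl)-3,4-dihydronaphthalen-1(2H)-one
Conditions: RhCl(PPh3)3 (10 mol %), but-2-yne (10 equiv), EtOH–toluene (1:1), 40 °C, dry-ice condenser; 8 added by syringe pump over 8 h
Reagents that add atoms: none
Why: Monovalent rhodium binds both alkynes of 8 and couples them oxidatively to a rhodacyclopentadiene, which creates the C4a–C8a bond and with it ring A; but-2-yne then coordinates and inserts into a Rh–C bond, and reductive elimination completes C5–C6 and C7–C8 and frees the catalyst. The closest known reaction type is the rhodium-catalysed crossed [2+2+2] cycloaddition of α,ω-diynes with monoalkynes, which is established for 1,7-diynes and for diynes with a carbonyl-conjugated terminus. Ring A closes as a six-membered carbocycle by intramolecular alkyne–alkyne coupling across the C1–C4 tether, and ring B closes as the new benzene ring by insertion and reductive elimination, driven by aromatisation. No stereocentre is created, and the hindered C8–C1' axis, whose bond is carried in with the aryl alkyne and not forged here, becomes stereogenic without control because the catalyst is achiral. The selectivity needed is chemoselectivity for capture of but-2-yne over a second molecule of 8, which a large excess of the cheap monoalkyne and a low stationary concentration of 8 should secure. Orientation is not in question, since but-2-yne has identical ends and the tether fixes which diyne carbons become C4a and C8a.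

**Step 5**
Reactants: 10 6,7-dimethyl-8-(2,4,5-trimethoxyphenyl)-3,4-dihydronaphthalen-1(2H)-one
Product: 11 2-hydroxy-6,7-dimethyl-8-(2,4,5-trimethoxyphenyl)naphthalene-1,4-dione
Conditions: KOtBu (4 equiv), O2 (1 atm), t-BuOH, rt; then 1 M HCl
Reagents that add atoms: dioxygen, O=O
Why: Base-mediated autoxidation of a 1-tetralone, in which the potassium enolate takes up O2 at C2, the resulting diosphenol is oxidised again at the benzylic C4, and the stable potassium salt of the 2-hydroxy-1,4-quinone results, a standard conversion of 1-tetralones into lawsone-type quinones that should leave the aryl methyl groups and aryl ethers untouched.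

**Step 6**
Reactants: 11 2-hydroxy-6,7-dimethyl-8-(2,4,5-trimethoxyphenyl)naphthalene-1,4-dione
Product: 12 2-methoxy-6,7-dimethyl-8-(2,4,5-trimethoxyphenyl)naphthalene-1,4-dione
Conditions: dry HCl in MeOH (about 1 M), reflux
Reagents that add atoms: methanol, CO
Why: Acid-catalysed Fischer-type etherification of a vinylogous carboxylic acid, in which methanol adds at C2 of the protonated hydroxyquinone and water is lost, the 2-methoxy-1,4-quinone being the thermodynamic product over the 4-methoxy-1,2-quinone isomer and the aryl methyl ethers being stable to methanolic acid.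

**Compound list**
1 | 2,4,5-trimethoxybenzaldehyde | COc1cc(OC)c(OC)cc1C=O | starting material
2 | 1-ethynyl-2,4,5-trimethoxybenzene | COc1cc(OC)c(OC)cc1C#C | intermediate
3 | hex-5-ynoic acid | C#CCCCC(=O)O | starting material
4 | 1-(1H-imidazol-1-yl)hex-5-yn-1-one (acyl imidazolide, formed in the flask) | C#CCCCC(=O)n1ccnc1 | intermediate
5 | N-methoxy-N-methylhex-5-ynamide | C#CCCCC(=O)N(C)OC | intermediate
6 | lithium (2,4,5-trimethoxyphenyl)acetylide (formed in the flask) | [Li]C#Cc1cc(OC)c(OC)cc1OC | intermediate
7 | lithium 3-[methoxy(methyl)amino]-1-(2,4,5-trimethoxyphenyl)octa-1,7-diyn-3-olate (racemic chelated adduct, formed in the flask) | [Li]OC(CCCC#C)(C#Cc1cc(OC)c(OC)cc1OC)N(C)OC | intermediate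
8 | 1-(2,4,5-trimethoxyphenyl)octa-1,7-diyn-3-one | C#CCCCC(=O)C#Cc1cc(OC)c(OC)cc1OC | intermediate
9 | but-2-yne | CC#CC | starting material
10 | 6,7-dimethyl-8-(2,4,5-trimethoxyphenyl)-3,4-dihydronaphthalen-1(2H)-one (racemic about the biaryl axis) | O=C1CCCc2cc(C)c(C)c(-c3cc(OC)c(OC)cc3OC)c21 | intermediate
11 | 2-hydroxy-6,7-dimethyl-8-(2,4,5-trimethoxyphenyl)naphthalene-1,4-dione | OC1=CC(=O)c2cc(C)c(C)c(-c3cc(OC)c(OC)cc3OC)c2C1=O | intermediate
12 | 2-methoxy-6,7-dimethyl-8-(2,4,5-trimethoxyphenyl)naphthalene-1,4-dione | COC1=CC(=O)c2cc(C)c(C)c(-c3cc(OC)c(OC)cc3OC)c2C1=O | target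

**Total step count:** 6
**Longest linear sequence:** 5 steps (1 → 2 → 8 → 10 → 11 → 12; the branch from 3 is equally long)

**Three steps most likely to fail**

Step 4. The diyne may oligomerise with itself faster than the rhodacycle captures the sluggish, volatile internal alkyne, or the ortho-substituted aryl alkyne terminus may enter the metallacycle too slowly, so that conversion to the crossed arene stays low. The fallback builds ring B by a Diels–Alder reaction onto a preformed quinone ring. It sets out from 1 and comes back to the route at 12, so steps 5 and 6 are then not needed. Wittig olefination of 1 with 3-(triphenylphosphoranylidene)butan-2-one (toluene, reflux) should give (E)-3-methyl-4-(2,4,5-trimethoxyphenyl)but-3-en-2-one F1. Methylenation with Ph3P=CH2 (from Ph3PCH3Br and KOtBu, THF) should give (E)-2,3-dimethyl-1-(2,4,5-trimethoxyphenyl)buta-1,3-diene F2. Thermal cycloaddition of F2 at the unsubstituted double bond of 2-methoxy-1,4-benzoquinone (toluene, 80 °C, no Lewis acid) should give the racemic cis-fused endo adduct 2-methoxy-6,7-dimethyl-8-(2,4,5-trimethoxyphenyl)-4a,5,8,8a-tetrahydronaphthalene-1,4-dione F3. The unsubstituted diene terminus is expected to bond to the quinone carbon that is β to the carbonyl not deactivated by the methoxy group, which places the aryl at C8; this orientation is an expectation from frontier-orbital reasoning and would need checking. Enolisation with Et3N and dehydrogenation with DDQ (benzene, reflux) should then aromatise ring B and give 12.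

Step 5. The hydroxyquinone anion may be cleaved oxidatively by peroxide intermediates, or the oxidation may stall at the diosphenol stage. The fallback introduces the oxygens one stage at a time. It sets out from 10 and comes back at 11. Oxidation with SeO2 (dioxane–AcOH, reflux) should give 6,7-dimethyl-8-(2,4,5-trimethoxyphenyl)naphthalene-1,2-dione F4. Thiele–Winter acetoxylation (Ac2O, cat. H2SO4, rt) should give 6,7-dimethyl-8-(2,4,5-trimethoxyphenyl)naphthalene-1,2,4-triyl triacetate F5. Methanolysis with K2CO3 in MeOH under air should give the triol, which oxidises in the air to 11.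

Step 3. The tetrahedral adduct may collapse early, so that the released amine or a second acetylide adds to the electrophilic ynone, or proton transfer from the terminal alkyne of 5 may quench the acetylide. The fallback forms the C2–C3 bond by aldehyde addition and adjusts the oxidation level afterwards. It sets out from 5 and comes back at 8. Reduction of 5 with iBu2AlH (THF, −78 °C) should give hex-5-ynal F6. Addition of lithium acetylide 6 (THF, −78 °C) should give racemic 1-(2,4,5-trimethoxyphenyl)octa-1,7-diyn-3-ol F7. Oxidation of the propargylic alcohol with MnO2 (CH2Cl2, rt) should give 8.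

**Further compounds**
F1 | step 4 | (E)-3-methyl-4-(2,4,5-trimethoxyphenyl)but-3-en-2-one | COc1cc(OC)c(OC)cc1/C=C(\C)C(C)=O
F2 | step 4 | (E)-2,3-dimethyl-1-(2,4,5-trimethoxyphenyl)buta-1,3-diene | COc1cc(OC)c(OC)cc1/C=C(\C)C(C)=C
F3 | step 4 | racemic cis-fused endo adduct 2-methoxy-6,7-dimethyl-8-(2,4,5-trimethoxyphenyl)-4a,5,8,8a-tetrahydronaphthalene-1,4-dione (H-4a, H-8 and H-8a on one face; one enantiomer drawn) | COC1=CC(=O)[C@@H]2CC(C)=C(C)[C@H](c3cc(OC)c(OC)cc3OC)[C@@H]2C1=O
F4 | step 5 | 6,7-dimethyl-8-(2,4,5-trimethoxyphenyl)naphthalene-1,2-dione | O=C1C=Cc2cc(C)c(C)c(-c3cc(OC)c(OC)cc3OC)c2C1=O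
F5 | step 5 | 6,7-dimethyl-8-(2,4,5-trimethoxyphenyl)naphthalene-1,2,4-triyl triacetate | CC(=O)Oc1cc(OC(C)=O)c2cc(C)c(C)c(-c3cc(OC)c(OC)cc3OC)c2c1OC(C)=O
F6 | step 3 | hex-5-ynal | C#CCCCC=O
F7 | step 3 | racemic 1-(2,4,5-trimethoxyphenyl)octa-1,7-diyn-3-ol | C#CCCCC(O)C#Cc1cc(OC)c(OC)cc1OC
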